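## Structural features

The target is a diaryl ether with no stereocentres. Ring A is a salicylic acid (CO2H at C1, OH at C2) with a 3-methylbut-2-enyl (prenyl) group at C3 and the ether oxygen at C6; ring B carries the ether oxygen at C1', a free phenol at C2', a methyl group at C4' and a hydroxymethyl group at C6'. The ether oxygen joins a ring B carbon flanked by two ortho substituents to a ring A carbon ortho to the carboxyl group, and both rings are electron-rich, so a direct aryl–oxygen coupling would be hindered and poorly activated; this bond, together with the four contiguous substituents C6–C1–C2–C3 of ring A, is the real difficulty. The fragile groups are the prenyl alkene next to a phenol (acid closes it to a chroman; hydrogenation and strong oxidants are excluded), the benzylic alcohol on an electron-rich ring (it ionises in acid), and the salicylic acid, which can lactonise onto the hydroxymethyl group or decarboxylate. The key step exploits the fact that C1'(OAr)–C2'(OH)–C3'(H) of ring B has the pattern of an aryloxyacetone and C4'(CH3)–C5'(H)–C6'(CH2OH) that of an acetylpyruvate ester, so ring B can be built on an oxygen that was attached to ring A by a simple alkylation. A bromine at C1 of ring A blocks that position during the Claisen rearrangement and holds the place of the carboxyl group.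

## Logic of the disconnections

21 ⇒ 20. The last bond cut is the O–CH2 bond of a methoxymethyl acetal on the C2 oxygen of ring A. This phenol must be masked through base, hydride and organolithium chemistry, and an acetal oxygen next to C1 also helps to hold a metal there. The gain is one protecting group; the demand is a final acid mild enough to leave the prenyl alkene and the benzylic alcohol of 21 alone.

20 ⇒ 17. The C1–CO2H bond is cut. A carboxyl or ester at C1 could not be carried through the ring B construction, because the C1' carbanion would acylate itself on it, so bromine stands in. The forward step must exchange bromine for lithium in a molecule with two hydroxyls, so these are deprotonated first and the carbanion is kept cold.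

17 ⇒ 15. The hydroxymethyl group at C6' is taken back to an ester; no skeletal bond is cut. The ester is what the annulation delivers, and it must be reduced before the organolithium step, otherwise the aryllithium would close onto it. The hydride must spare the aryl bromide.

15 ⇒ 8 + 11. Ring B is cut at C1'–C6' and C3'–C4'. This removes the whole ring and leaves the ether oxygen on an sp3 carbon, so the hindered diaryl ether becomes an alkyl aryl ether, and one step then forms the ring with all four substituents at the right oxidation level. The demands are heavy. The first bond must form at the aryloxy-bearing carbon of 8. Because the acetyl methyl of 11 is enolisable as well, the ring-closing aldol has a choice of direction that the substrate must bias. 11 carries an ethoxy, not a methoxy, leaving group, so that the alkoxide set free is the one already present in the ester and no ester scrambling can occur. Ring A carries bromine and an acetal, both inert to base.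

11 ⇒ 9. The enol ether C–O bond is cut. 9 is an acidic diketone that would only be deprotonated under the annulation conditions; etherification at the C2 oxygen turns it into a 1,3-dielectrophile with a leaving group at the future C6'. The forward step must etherify the carbonyl next to the ester and not the acetyl group.

8 ⇒ 7. The trisubstituted alkene of the prenyl group is cut by a metathesis transform to a terminal allyl group, which a Claisen rearrangement can place regiospecifically. The forward step needs a catalyst that tolerates ketone, bromide and acetal.

7 ⇒ 6. The acetal O–C bond is cut to free the C2 hydroxyl. In 6 this is the only hydroxyl, so the protection needs no selectivity.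

6 ⇒ 4. The C3–allyl bond is cut by a retro-Claisen transform that returns the allyl group to the C2 oxygen. Bromine at C1 leaves only C3 open, so the regiochemistry is enforced, and the oxygen that carried the allyl group emerges as the one free hydroxyl. The demand is that the aryloxy ketone survive the heat.

4 ⇒ 2 + 3. The O–CH2 bond of the acetonyl ether is cut. Placing this group while only one hydroxyl is free avoids having to distinguish the two hydroxyls of a rearranged resorcinol, where only sterics would tell them apart. The forward step is a plain phenoxide alkylation.

2 ⇒ 1. The allyl–oxygen bond is cut, leading to the symmetrical 1. Symmetry frees the first alkylation of any regiochemistry; it only has to be stopped at the mono-ether.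

## Other disconnections considered

Alternative 1: The cut runs through C1'–C2' and C5'–C6', so ring B is made as a spiro cyclohexene on C2 of a benzofuran-3-one. In the forward sense the siloxy diene A2 adds across the exocyclic alkene of the alkylidene coumaranone A1 to give the spiro adduct A3. Afterwards the C2' silyl ether would be oxidised to a ketone, the spiro 1,3-diketone opened by retro-Claisen cleavage of the bond between the coumaranone carbonyl and C1' (which releases the ring A carboxyl and the diaryl ether together), ring B dehydrogenated to the phenol, and the allyl ether converted to the C3 prenyl group by Claisen rearrangement and cross-metathesis.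
- In its favour: like the chosen plan it puts the ether oxygen on a non-aromatic carbon, so no hindered aryl–oxygen coupling is needed. The regiochemistry of a 1-oxygenated diene with an enone is dependable, and the three stereocentres of A3 are irrelevant because all are destroyed.
- Where it is better: the carboxyl carbon is present from the start as the coumaranone carbonyl, whereas the chosen plan needs a bromine placeholder and an organolithium carboxylation.
- Against it: A1 is a trisubstituted dienophile that must create a quaternary centre, and it could instead tautomerise to an aromatic 3-hydroxybenzofuran or lose its allylic silyloxy group. Ring B would arrive two oxidation events short of aromatic, and the retro-Claisen step must break the right one of two acyl–C1' bonds.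
- Comparison: on structure the two plans are equal. On mechanism the pericyclic regiocontrol is at least the equal of, and probably firmer than, the acidity- and sterics-based regiocontrol of the annulation 8 + 11 → 15. On step economy the chosen plan is clearly ahead, because it gives ring B aromatic and correctly oxidised in one step.

Alternative 2: The cut is at C3–C4 and C1–C6 of ring A, which is made as a cyclohexane-1,3-dione and aromatised late. In the forward sense the dianion of the keto ester A4 adds through its γ-carbon to the acrylate A5 and the β-keto ester carbon closes the ring by Dieckmann condensation to give A6. The C6 enol oxygen would then be arylated by a ring B partner, or a ring B phenol such as A9 added to a vinylogous halide made from A6, and ring A dehydrogenated.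
- Where it is better: the prenyl group is placed by the carbon chain itself, with no Claisen rearrangement or metathesis, and the carboxyl carbon is an ester from the first step.
- Against it: the hardest bond is left undone. The ether must be made from a vinylogous acid whose two carbonyls (C2 and C6) differ only by the neighbouring prenyl group, with a ring B partner that reacts through its more hindered catechol oxygen and needs its own synthesis. Ring A must then be dehydrogenated in the presence of a prenyl group and benzylic positions.
- Comparison: on structure it is superior for ring A and inferior for the ether. On mechanism its key step is as well precedented as that of the chosen plan, but the later O-arylation and aromatisation are less secure. On step economy it would be no shorter once ring B and the redox steps are counted.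

Alternative 3: The cut is at C6–O and C1–CO2H; no ring is formed. In the forward sense fluoride releases the aryne A8 from the silyl aryl triflate A7, the cesium salt of the phenol A9 adds at C6, and the C1 aryl anion is trapped by carboxylation to give A10, which needs only global deprotection.
- Where it is better: it is the most convergent plan, with two bonds formed in one operation and the shortest sequence after the union. The regiochemistry fits well, since a nucleophile adds meta to the alkoxy group of a 3-alkoxyaryne and leaves the anion ortho to it, which are exactly the sites required.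
- Against it: A7 and A9 each need several steps, and A9 needs its catechol oxygens differentiated. The phenoxide is flanked by two ortho substituents and would be partly tied up as a carbonate under carboxylation conditions. The aryl anion can be protonated instead of carboxylated, and the aryne can undergo an ene reaction with the allylic hydrogens of a prenyl group.
- Comparison: a three-component union of a hindered phenoxide, an aryne and a carboxylating agent lacks close precedent, whereas every step of the chosen route is of a known type. On structure and convergence the alternative is better; on mechanism it is less secure; its overall step count would be similar once both fragments are made.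

Key step: step 7

Assumption: the alkene of 11 is drawn as the (Z) isomer; the geometry has no bearing on the route, because the addition–elimination of step 7 erases it.

## Route

Step 1
Reactants: 1 2-bromobenzene-1,3-diol
Product: 2 2-bromo-3-(prop-2-enyloxy)phenol
Conditions: allyl bromide (1.0 equiv), K2CO3 (1.1 equiv), acetone, reflux
Reagents that add atoms: allyl bromide C=CCBr
Why: Williamson ether synthesis on the mono-phenoxide of a symmetrical diol; the first alkylation cannot give regioisomers, and unreacted 1 and the bis-ether should be separable by polarity so that 1 can be recycled.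

Step 2
Reactants: 2 2-bromo-3-(prop-2-enyloxy)phenol; 3 chloroacetone
Product: 4 1-[2-bromo-3-(prop-2-enyloxy)phenoxy]propan-2-one
Conditions: K2CO3 (1.5 equiv), KI (cat.), acetone, reflux
Reagents that add atoms: none
Why: Williamson O-alkylation by SN2 at an α-halo ketone with iodide catalysis; only one hydroxyl is left, so the oxygen that will become the diaryl ether oxygen is fixed without any site selectivity.

Step 3
Reactants: 4 1-[2-bromo-3-(prop-2-enyloxy)phenoxy]propan-2-one
Product: 6 1-[2-bromo-3-hydroxy-4-(prop-2-enyl)phenoxy]propan-2-one, via ortho-dienone 5 (not isolated)
Conditions: N,N-diethylaniline, 190 °C, sealed tube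
Reagents that add atoms: none
Why: Aromatic Claisen rearrangement; one ortho position of the allyloxy group carries bromine, so the [3,3] shift should deliver the allyl group to C3 of ring A and dienone 5 enolises to the phenol, while the amine solvent keeps the medium free of acid that could harm the ketone or cyclise the allyl phenol.

Step 4
Reactants: 6 1-[2-bromo-3-hydroxy-4-(prop-2-enyl)phenoxy]propan-2-one
Product: 7 1-[2-bromo-3-(methoxymethoxy)-4-(prop-2-enyl)phenoxy]propan-2-one
Conditions: MeOCH2Cl (1.5 equiv), i-Pr2NEt (2 equiv), Bu4NI (cat.), CH2Cl2, 0 °C → rt
Reagents that add atoms: chloromethyl methyl ether COCCl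
Why: Alkylation of the acidic ortho-bromophenol by an α-chloro ether through its oxocarbenium ion; the amine base is too weak to enolise the ketone, and the only free hydroxyl is the one to be protected.

Step 5
Reactants: 7 1-[2-bromo-3-(methoxymethoxy)-4-(prop-2-enyl)phenoxy]propan-2-one
Product: 8 1-[2-bromo-3-(methoxymethoxy)-4-(3-methylbut-2-enyl)phenoxy]propan-2-one
Conditions: 2-methyl-2-butene (excess), second-generation Grubbs catalyst RuCl2(PCy3)(H2IMes)(=CHPh) (5 mol %), CH2Cl2, 40 °C
Reagents that add atoms: 2-methyl-2-butene CC=C(C)C
Why: Olefin cross-metathesis of a terminal allyl arene with a trisubstituted alkene, driven by loss of propene; the ketone, aryl bromide and acetal should not interfere with the ruthenium carbene.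

Step 6
Reactants: 9 ethyl 2,4-dioxopentanoate
Product: 11 ethyl (Z)-2-ethoxy-4-oxopent-2-enoate, via diethyl ketal 10 (not isolated)
Conditions: HC(OEt)3 (1.5 equiv), NH4Cl (cat.), EtOH, rt; distillation
Reagents that add atoms: triethyl orthoformate CCOC(OCC)OCC
Why: Acid-catalysed ketalisation by the orthoformate at the more electrophilic C2 carbonyl, next to the ester, followed by loss of ethanol toward the doubly activated C3 methylene gives the conjugated enol ether; this turns an acidic diketone into a 1,3-dielectrophile with a leaving group at the future C6'.

Step 7
Reactants: 8 1-[2-bromo-3-(methoxymethoxy)-4-(3-methylbut-2-enyl)phenoxy]propan-2-one; 11 ethyl (Z)-2-ethoxy-4-oxopent-2-enoate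
Product: 15 ethyl 2-[2-bromo-3-(methoxymethoxy)-4-(3-methylbut-2-enyl)phenoxy]-3-hydroxy-5-methylbenzoate, via acyclic enedione 12 (not isolated), via cyclic aldol 13 (not isolated), via cyclohexadienone 14 (not isolated)
Conditions: KOt-Bu (1.2 equiv), THF, 0 °C → rt, then 50 °C; AcOH quench
Reagents that add atoms: none
Why: KOt-Bu equilibrates the enolates of 8, and the aryloxy-stabilised one adds through C1' to the ethoxy-bearing carbon of 11 (β to the acetyl group) and expels ethoxide, a Michael addition–elimination that forms C1'–C6' and gives 12. 12 is at once deprotonated at C1' to a vinylogous diketonate through which alkene geometry and position equilibrate; the C3' methyl enolate then adds to the acetyl carbonyl C4' in a 6-(enolendo)-exo-trig aldol (13), the only ring closed in this step. E1cB loss of water gives dienone 14, whose enolisation is the irreversible aromatisation to 15. The closest known reaction type is the base-mediated [3+3] phenol annulation of methyl ketones with β-alkoxy enones, ynones or vinamidinium salts, the ring closure being that of a 2-ene-1,5-dione to a phenol. The stereocentres of 12 and 13 are transient and vanish on aromatisation, so no stereocontrol is needed. Two regiochemical choices are required: the first bond must form at C1' and not at C3', which the acidifying aryloxy group and the irreversible loss of ethoxide (against reversible aldol additions) should secure. The aldol must then run from C3' to C4' and not from the acetyl methyl of the former 11 to C2'; this is favoured because C2' is screened by the ortho-bromoaryloxy-bearing C1' and is a conjugated carbonyl in the push–pull tautomer ArO–C1'=C6'–CO2Et, whereas C4' is an unhindered methyl ketone, and closure onto the ester would be a disfavoured 5-(enolendo) process. The ethoxide leaving group matches the ethyl ester, so ester exchange is degenerate, and the bromine is inert where a ring A ester would be acylated by the C1' carbanion.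

Step 8
Reactants: 15 ethyl 2-[2-bromo-3-(methoxymethoxy)-4-(3-methylbut-2-enyl)phenoxy]-3-hydroxy-5-methylbenzoate
Product: 17 2-[2-bromo-3-(methoxymethoxy)-4-(3-methylbut-2-enyl)phenoxy]-3-(hydroxymethyl)-5-methylphenol, via aldehyde 16 (not isolated)
Conditions: i-Bu2AlH (4 equiv), CH2Cl2, −78 → 0 °C; aq. KNaC4H4O6
Reagents that add atoms: none
Why: Hydride reduction of the aryl ester through aldehyde 16 to the benzylic alcohol, one equivalent of hydride being consumed by the phenol; aryl bromide, acetal and alkene are inert, and removing the ester now prevents its attack by the aryllithium of step 9 (xanthone formation).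

Step 9
Reactants: 17 2-[2-bromo-3-(methoxymethoxy)-4-(3-methylbut-2-enyl)phenoxy]-3-(hydroxymethyl)-5-methylphenol
Product: 20 6-[2-hydroxy-6-(hydroxymethyl)-4-methylphenoxy]-2-(methoxymethoxy)-3-(3-methylbut-2-enyl)benzoic acid, via disodium salt 18 (not isolated), via aryllithium 19 (not isolated)
Conditions: NaH (2.2 equiv), THF, 0 °C → rt; t-BuLi (2.2 equiv), −78 °C; CO2 (g), −78 °C → rt; cold aq. HCl to pH 3
Reagents that add atoms: carbon dioxide O=C=O
Why: Both hydroxyls are deprotonated first (18) so that no proton can quench the carbanion; bromine–lithium exchange, with the second equivalent of t-BuLi destroying the tert-butyl bromide, gives aryllithium 19 held between the methoxymethoxy and aryloxy oxygens, and its carboxylation by CO2 is the classical route to 2,6-dioxygenated benzoic acids.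

Step 10
Reactants: 20 6-[2-hydroxy-6-(hydroxymethyl)-4-methylphenoxy]-2-(methoxymethoxy)-3-(3-methylbut-2-enyl)benzoic acid
Product: 21 2-hydroxy-6-[2-hydroxy-6-(hydroxymethyl)-4-methylphenoxy]-3-(3-methylbut-2-enyl)benzoic acid
Conditions: aq. HCl (2 M), THF, rt → 40 °C
Reagents that add atoms: none
Why: Acid hydrolysis of the phenolic methoxymethyl acetal, helped by the neighbouring carboxylic acid; dilute aqueous acid in a non-alcoholic solvent at mild temperature is chosen so that the prenyl alkene is not protonated (no chroman), the benzylic alcohol is not etherified, and the hindered 2,6-disubstituted acid neither esterifies nor lactonises.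

## Compound list

1 | 2-bromobenzene-1,3-diol (2-bromoresorcinol) | Oc1cccc(O)c1Br | starting material
2 | 2-bromo-3-(prop-2-enyloxy)phenol | C=CCOc1cccc(O)c1Br | intermediate
3 | chloroacetone (1-chloropropan-2-one) | CC(=O)CCl | starting material
4 | 1-[2-bromo-3-(prop-2-enyloxy)phenoxy]propan-2-one | CC(=O)COc1cccc(OCC=C)c1Br | intermediate
5 | racemic 2-bromo-3-(2-oxopropoxy)-6-(prop-2-enyl)cyclohexa-2,4-dien-1-one | C=CCC1C=CC(OCC(C)=O)=C(Br)C1=O | intermediate
6 | 1-[2-bromo-3-hydroxy-4-(prop-2-enyl)phenoxy]propan-2-one | CC(=O)COc1ccc(CC=C)c(O)c1Br | intermediate
7 | 1-[2-bromo-3-(methoxymethoxy)-4-(prop-2-enyl)phenoxy]propan-2-one | CC(=O)COc1ccc(CC=C)c(OCOC)c1Br | intermediate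
8 | 1-[2-bromo-3-(methoxymethoxy)-4-(3-methylbut-2-enyl)phenoxy]propan-2-one | CC(=O)COc1ccc(CC=C(C)C)c(OCOC)c1Br | intermediate
9 | ethyl 2,4-dioxopentanoate | CCOC(=O)C(=O)CC(C)=O | starting material
10 | ethyl 2,2-diethoxy-4-oxopentanoate | CCOC(=O)C(OCC)(OCC)CC(C)=O | intermediate
11 | ethyl (Z)-2-ethoxy-4-oxopent-2-enoate | CCOC(=O)/C(OCC)=C/C(C)=O | intermediate
12 | racemic ethyl (E)-2-{1-[2-bromo-3-(methoxymethoxy)-4-(3-methylbut-2-enyl)phenoxy]-2-oxopropyl}-4-oxopent-2-enoate | CCOC(=O)/C(=C/C(C)=O)C(Oc1ccc(CC=C(C)C)c(OCOC)c1Br)C(C)=O | intermediate
13 | ethyl 6-[2-bromo-3-(methoxymethoxy)-4-(3-methylbut-2-enyl)phenoxy]-3-hydroxy-3-methyl-5-oxocyclohex-1-ene-1-carboxylate (racemic, mixture of diastereomers) | CCOC(=O)C1=CC(C)(O)CC(=O)C1Oc2ccc(CC=C(C)C)c(OCOC)c2Br | intermediate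
14 | racemic ethyl 6-[2-bromo-3-(methoxymethoxy)-4-(3-methylbut-2-enyl)phenoxy]-3-methyl-5-oxocyclohexa-1,3-diene-1-carboxylate | CCOC(=O)C1=CC(C)=CC(=O)C1Oc2ccc(CC=C(C)C)c(OCOC)c2Br | intermediate
15 | ethyl 2-[2-bromo-3-(methoxymethoxy)-4-(3-methylbut-2-enyl)phenoxy]-3-hydroxy-5-methylbenzoate | CCOC(=O)c1cc(C)cc(O)c1Oc1ccc(CC=C(C)C)c(OCOC)c1Br | intermediate
16 | 2-[2-bromo-3-(methoxymethoxy)-4-(3-methylbut-2-enyl)phenoxy]-3-hydroxy-5-methylbenzaldehyde | O=Cc1cc(C)cc(O)c1Oc1ccc(CC=C(C)C)c(OCOC)c1Br | intermediate
17 | 2-[2-bromo-3-(methoxymethoxy)-4-(3-methylbut-2-enyl)phenoxy]-3-(hydroxymethyl)-5-methylphenol | OCc1cc(C)cc(O)c1Oc1ccc(CC=C(C)C)c(OCOC)c1Br | intermediate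
18 | disodium 2-[2-bromo-3-(methoxymethoxy)-4-(3-methylbut-2-enyl)phenoxy]-5-methyl-3-(oxidomethyl)phenolate | [Na+].[Na+].[O-]Cc1cc(C)cc([O-])c1Oc1ccc(CC=C(C)C)c(OCOC)c1Br | intermediate
19 | aryllithium from 18 by bromine–lithium exchange at C1 of ring A (disodium salt) | [Na+].[Na+].[O-]Cc1cc(C)cc([O-])c1Oc1ccc(CC=C(C)C)c(OCOC)c1[Li] | intermediate
20 | 6-[2-hydroxy-6-(hydroxymethyl)-4-methylphenoxy]-2-(methoxymethoxy)-3-(3-methylbut-2-enyl)benzoic acid | OCc1cc(C)cc(O)c1Oc1ccc(CC=C(C)C)c(OCOC)c1C(=O)O | intermediate
21 | 2-hydroxy-6-[2-hydroxy-6-(hydroxymethyl)-4-methylphenoxy]-3-(3-methylbut-2-enyl)benzoic acid | CC(C)=CCc1ccc(Oc2c(O)cc(C)cc2CO)c(C(=O)O)c1O | target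

## Step count and least certain steps

Total: 10 steps. Longest linear sequence: 9 steps (steps 1–5 and 7–10, from 1 to 21); step 6 is a one-step branch.

Step 7 (key step). The most likely failures are ring closure in the reverse aldol sense (the acetyl methyl of the former 11 adding to the C2' carbonyl instead of C3' adding to C4') and formation of the first bond through the methyl enolate of 8; both would transpose substituents on ring B. The fallback sets out from 8 and replaces 11 by diethyl but-2-ynedioate, which has no enolisable methyl group. Conjugate addition of the same C1' enolate (KOt-Bu, THF) should give the fumarate-type Michael adduct diethyl (E)-2-{1-[2-bromo-3-(methoxymethoxy)-4-(3-methylbut-2-enyl)phenoxy]-2-oxopropyl}but-2-enedioate F1. F1 can only close by Claisen condensation of C3' onto the remote ester, giving the resorcinol ester ethyl 2-[2-bromo-3-(methoxymethoxy)-4-(3-methylbut-2-enyl)phenoxy]-3,5-dihydroxybenzoate F2. Triflation of the unhindered 5-hydroxyl (PhNTf2, K2CO3), the 3-hydroxyl being screened by the neighbouring aryloxy group, would give ethyl 2-[2-bromo-3-(methoxymethoxy)-4-(3-methylbut-2-enyl)phenoxy]-3-hydroxy-5-(trifluoromethylsulfonyloxy)benzoate F3. A Stille methylation (SnMe4, PdCl2(PPh3)2, LiCl, DMF), under conditions where an unhindered triflate is expected to react before a hindered electron-rich bromide, comes back to the route at 15.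

Step 9. The likely failures are protonation of the aryllithium by incompletely deprotonated hydroxyls (loss of bromine without carboxylation), poor solubility of the polyanion, and expulsion of the ring B aryloxide from the ortho-lithiated diaryl ether if the mixture warms. The fallback sets out from 17 and removes the acidic protons: silylation (t-BuMe2SiCl, imidazole, DMF) gives the bis(tert-butyldimethylsilyl) ether F4; t-BuLi (2.1 equiv, THF, −78 °C) gives the aryllithium F5; carboxylation gives the bis(silyl) acid F6; and Bu4NF in THF removes both silyl groups and comes back to the route at 20.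

Step 3. The likely failures are thermal degradation or self-condensation of the aryloxy ketone at the rearrangement temperature, and migration to the bromine-bearing ortho position followed by a Cope shift to the para position. The fallback sets out from 2, which has no ketone. Claisen rearrangement of 2 under the same conditions passes through the ortho-dienone 2-bromo-3-hydroxy-6-(prop-2-enyl)cyclohexa-2,4-dien-1-one F7 to 2-bromo-4-(prop-2-enyl)benzene-1,3-diol F8. Alkylation of F8 with 3 (K2CO3, acetone) at the less hindered hydroxyl, remote from the allyl group, comes back to the route at 6. This trades the thermal risk for a site selectivity that rests on sterics alone.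

Step 6. The likely failures are etherification at the acetyl oxygen instead of the C2 oxygen (which would transpose methyl and ester on ring B in step 7) and incomplete loss of ethanol from 10. The fallback leaves 9 aside and uses an acceptor whose electrophilic site is unambiguous. Ethyl propiolate and acetaldehyde (LiN(SiMe3)2, THF, −78 °C) give racemic ethyl 4-hydroxypent-2-ynoate F9, and oxidation with MnO2 gives ethyl 4-oxopent-2-ynoate F10. The fallback joins the route at 8: under the conditions of step 7 the C1' enolate of 8 should add to the alkyne carbon β to the ketone of F10, and protonation comes back to the route at 12, which goes on to 15.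

## Further compounds

F1 | step 7 | racemic diethyl (E)-2-{1-[2-bromo-3-(methoxymethoxy)-4-(3-methylbut-2-enyl)phenoxy]-2-oxopropyl}but-2-enedioate | CCOC(=O)/C=C(C(Oc1ccc(CC=C(C)C)c(OCOC)c1Br)C(C)=O)/C(=O)OCC
F2 | step 7 | ethyl 2-[2-bromo-3-(methoxymethoxy)-4-(3-methylbut-2-enyl)phenoxy]-3,5-dihydroxybenzoate | CCOC(=O)c1cc(O)cc(O)c1Oc1ccc(CC=C(C)C)c(OCOC)c1Br
F3 | step 7 | ethyl 2-[2-bromo-3-(methoxymethoxy)-4-(3-methylbut-2-enyl)phenoxy]-3-hydroxy-5-(trifluoromethylsulfonyloxy)benzoate | CCOC(=O)c1cc(OS(=O)(=O)C(F)(F)F)cc(O)c1Oc1ccc(CC=C(C)C)c(OCOC)c1Br
F4 | step 9 | bis(tert-butyldimethylsilyl) ether of 17 (silyl groups on the phenolic and the benzylic oxygen) | Cc1cc(O[Si](C)(C)C(C)(C)C)c(Oc2ccc(CC=C(C)C)c(OCOC)c2Br)c(CO[Si](C)(C)C(C)(C)C)c1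
F5 | step 9 | aryllithium from F4 by bromine–lithium exchange at C1 of ring A | Cc1cc(O[Si](C)(C)C(C)(C)C)c(Oc2ccc(CC=C(C)C)c(OCOC)c2[Li])c(CO[Si](C)(C)C(C)(C)C)c1
F6 | step 9 | 6-[2-(tert-butyldimethylsilyloxy)-6-(tert-butyldimethylsilyloxymethyl)-4-methylphenoxy]-2-(methoxymethoxy)-3-(3-methylbut-2-enyl)benzoic acid | Cc1cc(O[Si](C)(C)C(C)(C)C)c(Oc2ccc(CC=C(C)C)c(OCOC)c2C(=O)O)c(CO[Si](C)(C)C(C)(C)C)c1
F7 | step 3 | racemic 2-bromo-3-hydroxy-6-(prop-2-enyl)cyclohexa-2,4-dien-1-one | C=CCC1C=CC(O)=C(Br)C1=O
F8 | step 3 | 2-bromo-4-(prop-2-enyl)benzene-1,3-diol | C=CCc1ccc(O)c(Br)c1O
F9 | step 6 | racemic ethyl 4-hydroxypent-2-ynoate | CCOC(=O)C#CC(C)O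
F10 | step 6 | ethyl 4-oxopent-2-ynoate | CCOC(=O)C#CC(C)=O
A1 | alternative 1 | (Z)-4-(allyloxy)-2-[2-(tert-butyldimethylsilyloxy)ethylidene]benzofuran-3(2H)-one | C=CCOc1cccc2c1C(=O)/C(=C/CO[Si](C)(C)C(C)(C)C)O2
A2 | alternative 1 | (E)-1-(trimethylsilyloxy)-3-methylbuta-1,3-diene | C=C(C)/C=C/O[Si](C)(C)C
A3 | alternative 1 | racemic endo adduct 4-(allyloxy)-6'-(tert-butyldimethylsilyloxymethyl)-4'-methyl-2'-(trimethylsilyloxy)spiro[benzofuran-2,1'-cyclohex-3'-en]-3-one, relative configuration as drawn | C=CCOc1cccc2c1C(=O)[C@]1(O2)[C@H](O[Si](C)(C)C)C=C(C)C[C@H]1CO[Si](C)(C)C(C)(C)C
A4 | alternative 2 | methyl 7-methyl-3-oxooct-6-enoate | COC(=O)CC(=O)CCC=C(C)C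
A5 | alternative 2 | methyl acrylate | C=CC(=O)OC
A6 | alternative 2 | racemic methyl 3-(3-methylbut-2-enyl)-2,6-dioxocyclohexane-1-carboxylate | COC(=O)C1C(=O)CCC(CC=C(C)C)C1=O
A7 | alternative 3 | 3-(methoxymethoxy)-4-(3-methylbut-2-enyl)-2-(trimethylsilyl)phenyl trifluoromethanesulfonate | COCOc1c(CC=C(C)C)ccc(OS(=O)(=O)C(F)(F)F)c1[Si](C)(C)C
A8 | alternative 3 | 3-(methoxymethoxy)-4-(3-methylbut-2-enyl)benzyne | COCOC1=C(CC=C(C)C)C=CC#C1
A9 | alternative 3 | 2-(tert-butyldimethylsilyloxymethyl)-6-(methoxymethoxy)-4-methylphenol | Cc1cc(CO[Si](C)(C)C(C)(C)C)c(O)c(OCOC)c1
A10 | alternative 3 | 6-[2-(tert-butyldimethylsilyloxymethyl)-6-(methoxymethoxy)-4-methylphenoxy]-2-(methoxymethoxy)-3-(3-methylbut-2-enyl)benzoic acid | CC(C)=CCc1ccc(Oc2c(OCOC)cc(C)cc2CO[Si](C)(C)C(C)(C)C)c(C(=O)O)c1OCOC
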